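**Retrosynthetic overview**

1. Xestin A ⇒ cut C3–C4 of the 3,6-dihydro-1,2-dioxin: acyclic peroxide 16, whose C6 methoxy peroxyketal carries the alkyl chain and a (Z)-CH=CH–SiMe3 group, and whose O2 carries C3 as the methoxy acetal of a CH2CO2Me unit.
2. 16 ⇒ cut O1–C6: dimethyl ketal 12 plus α-methoxy hydroperoxide 15 (ozonolysis of dimethyl (E)-hex-3-enedioate in methanol).
3. 12 ⇒ sorbyl acetate plus bromide 9 (copper-catalysed coupling, diene introduced last); 9 ⇒ 12-bromododecan-1-ol plus 3-(trimethylsilyl)prop-2-ynal.
4. Rings: the dioxine is the only ring of the target; it is closed last, in the key step, together with both stereocentres.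
5. Enabling feature: in the ring O1–O2–C3–C4=C5–C6, C3 is bound to O2 and allylic to the cis C4=C5 bond, so a peroxycarbenium ion O2=C3(+) lies at ring-closing distance from a vinylsilane carbon C4; C6 is a peroxyketal carbon (O1, OMe) whose configuration is reversible under acid.

Key step: step 10

Remark: the 3R,6R arrangement (OMe pseudo-axial, both carbon substituents pseudo-equatorial) is taken to be the thermodynamically preferred C6 anomer.
Remark: which antipode of the chiral acid gives 3R cannot be predicted with confidence and is to be fixed in a first screen; both antipodes are accessible.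

**Route**

Step 1
Reactants: 1 12-bromododecan-1-ol
Product: 2 2-[(12-bromododecyl)oxy]tetrahydro-2H-pyran
Conditions: 3,4-dihydro-2H-pyran, PPTS (cat.), CH2Cl2, rt
Reagents that add atoms: 3,4-dihydro-2H-pyran C1=COCCC1
Why: Acid-catalysed tetrahydropyranylation masks the hydroxyl group so that the bromide can be converted into a Grignard reagent; the new acetal centre is racemic and is removed in step 4.

Step 2
Reactants: 2 2-[(12-bromododecyl)oxy]tetrahydro-2H-pyran, 3 3-(trimethylsilyl)prop-2-ynal
Product: 5 15-(tetrahydro-2H-pyran-2-yloxy)-1-(trimethylsilyl)pentadec-1-yn-3-ol, via Grignard reagent 4 (not isolated)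
Conditions: Mg, THF, 40 °C; then 3, THF, −78 → 0 °C; aq. NH4Cl
Reagents that add atoms: none
Why: Grignard formation and 1,2-addition to the ynal, whose β-carbon is blocked by silicon, should give the propargylic alcohol; its configuration is irrelevant because the carbinol is oxidized in step 3.

Step 3
Reactants: 5 15-(tetrahydro-2H-pyran-2-yloxy)-1-(trimethylsilyl)pentadec-1-yn-3-ol
Product: 6 15-(tetrahydro-2H-pyran-2-yloxy)-1-(trimethylsilyl)pentadec-1-yn-3-one
Conditions: activated MnO2, CH2Cl2, rt
Reagents that add atoms: none
Why: MnO2 oxidation of a propargylic alcohol to the ynone is neutral and should leave the THP ether and the C–Si bond untouched.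

Step 4
Reactants: 6 15-(tetrahydro-2H-pyran-2-yloxy)-1-(trimethylsilyl)pentadec-1-yn-3-one
Product: 7 13,13-dimethoxy-15-(trimethylsilyl)pentadec-14-yn-1-ol
Conditions: HC(OMe)3, MeOH, TsOH·H2O (cat.), rt; then NaHCO3
Reagents that add atoms: trimethyl orthoformate COC(OC)OC; methanol CO
Why: Acid-catalysed ketalization with orthoformate as water scavenger should give the dimethyl ketal while the same methanolic acid removes the THP group by transacetalization; the silyl group shields the alkyne terminus against conjugate addition of methanol.

Step 5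
Reactants: 7 13,13-dimethoxy-15-(trimethylsilyl)pentadec-14-yn-1-ol
Product: 8 (14Z)-13,13-dimethoxy-15-(trimethylsilyl)pentadec-14-en-1-ol
Conditions: H2 (1 atm), Lindlar catalyst, quinoline, EtOAc, rt
Reagents that add atoms: none
Why: Lindlar semi-hydrogenation delivers both hydrogens syn and should give the (Z)-vinylsilane that the ring closure needs; nothing else reducible is present at this stage.

Step 6
Reactants: 8 (14Z)-13,13-dimethoxy-15-(trimethylsilyl)pentadec-14-en-1-ol
Product: 9 [(1Z)-15-bromo-3,3-dimethoxypentadec-1-en-1-yl]trimethylsilane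
Conditions: CBr4, PPh3, 2,6-lutidine, CH2Cl2, 0 °C
Reagents that add atoms: tetrabromomethane BrC(Br)(Br)Br
Why: Appel bromination of the primary alcohol runs under essentially neutral, buffered conditions that should spare the allylic ketal and the vinylsilane.

Step 7
Reactants: 9 [(1Z)-15-bromo-3,3-dimethoxypentadec-1-en-1-yl]trimethylsilane, 10 (2E,4E)-hexa-2,4-dien-1-yl acetate (sorbyl acetate)
Product: 12 [(1Z,17E,19E)-3,3-dimethoxyhenicosa-1,17,19-trien-1-yl]trimethylsilane, via Grignard reagent 11 (not isolated)
Conditions: Mg, THF; then 10, Li2CuCl4 (3 mol %), THF, −20 → 0 °C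
Reagents that add atoms: none
Why: Kochi-type copper-catalysed coupling of an alkyl Grignard reagent with a dienyl acetate should occur at the α-carbon with retention of the E,E geometry, the reaction type used for long-chain (E,E)-dienol pheromones; ketal and vinylsilane are inert to the Grignard reagent.

Step 8
Reactants: 13 dimethyl (E)-hex-3-enedioate
Product: 15 methyl 3-hydroperoxy-3-methoxypropanoate, via carbonyl oxide 14 (not isolated)
Conditions: O3, CH2Cl2/MeOH 1:1, −78 °C; N2 purge; concentration below 20 °C; chromatography
Reagents that add atoms: ozone O=[O+][O-]; methanol CO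
Why: Ozonolysis in methanol (Criegee mechanism) should give a carbonyl oxide that methanol traps as the α-methoxy hydroperoxide; the symmetry of the alkene allows only one hydroperoxide.

Step 9
Reactants: 12 [(1Z,17E,19E)-3,3-dimethoxyhenicosa-1,17,19-trien-1-yl]trimethylsilane, 15 methyl 3-hydroperoxy-3-methoxypropanoate
Product: 16 methyl 3-methoxy-3-{[(1Z,17E,19E)-3-methoxy-1-(trimethylsilyl)henicosa-1,17,19-trien-3-yl]peroxy}propanoate (mixture of four stereoisomers)
Conditions: PPTS (5 mol %), 5 Å MS, CH2Cl2, 0 °C → rt
Reagents that add atoms: none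
Why: In this acid-catalysed peroxyketal exchange the tertiary allylic dimethyl ketal should ionize far more easily than the ester-deactivated secondary acetal of 15, so the hydroperoxide captures the alkoxyallyl cation at C6 while the sieves take up methanol; both acetal centres form as mixtures, which is harmless because both are stereolabile in step 10.

Step 10
Reactants: 16 methyl 3-methoxy-3-{[(1Z,17E,19E)-3-methoxy-1-(trimethylsilyl)henicosa-1,17,19-trien-3-yl]peroxy}propanoate
Product: 19 xestin A, via peroxycarbenium ion 17 (not isolated), via 6-epimeric peroxyketal 18 (not isolated)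
Conditions: confined chiral imidodiphosphorimidate (IDPi) Brønsted acid (5 mol %, antipode fixed by screen), 4 Å MS, CH2Cl2 (0.01 M), −78 → −40 °C; then −20 °C; pH 7 buffer
Reagents that add atoms: none
Why: Proposed new method: the chiral acid (after the first turnover its silylated form) removes the C3 methoxy group of 16 to give peroxycarbenium ion 17 as a contact ion pair with the chiral anion; the (Z)-vinylsilane attacks it through its silicon-bearing carbon C4 in a chair-like 6-endo-trig closure (both alkene carbons and the O2=C3 bond lie inside the new 1,2-dioxine ring), and loss of Me3Si+ from the β-silyl cation restores C4=C5 as the cis alkene and regenerates the silylated catalyst. The closest known reaction types are the Lewis-acid generation of peroxycarbenium ions from peroxyacetals with capture by allylsilanes and silyl enol ethers, the silyl-Prins cyclization of (Z)-vinylsilyl homoallylic alcohols to cis-2,6-disubstituted dihydropyrans, and imidodiphosphorimidate-controlled asymmetric Prins cyclizations and additions of silicon nucleophiles to oxocarbenium ions. C3 is set by the chiral anion, which differentiates the two faces of the planar peroxycarbenium carbon while the CH2CO2Me arm sits equatorial in the chair. C6 is set thermodynamically: the tertiary allylic methoxy peroxyketal ionizes reversibly under the same acid (return by Me3SiOMe), so both C6 epimers of 16 and the kinetic 6-epimer 18 should drain into the anomer with pseudo-axial OMe and both carbon substituents pseudo-equatorial, which is the 3R,6R arrangement of 19. The selectivity needed is productive ionization at C3 in the presence of the more easily ionized C6 centre; it is secured because ionization at C6 is degenerate and reversible whereas C–C bond formation with desilylation is irreversible, and because the β-silicon effect makes C4, not the remote side-chain diene, the fastest nucleophile within reach.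

**Compound list**

1 | 12-bromododecan-1-ol | OCCCCCCCCCCCCBr | starting material
2 | 2-[(12-bromododecyl)oxy]tetrahydro-2H-pyran (racemic) | BrCCCCCCCCCCCCOC1CCCCO1 | intermediate
3 | 3-(trimethylsilyl)prop-2-ynal | C[Si](C)(C)C#CC=O | starting material
4 | [12-(tetrahydro-2H-pyran-2-yloxy)dodecyl]magnesium bromide | Br[Mg]CCCCCCCCCCCCOC1CCCCO1 | intermediate (not isolated)
5 | 15-(tetrahydro-2H-pyran-2-yloxy)-1-(trimethylsilyl)pentadec-1-yn-3-ol (stereoisomer mixture) | C[Si](C)(C)C#CC(O)CCCCCCCCCCCCOC1CCCCO1 | intermediate
6 | 15-(tetrahydro-2H-pyran-2-yloxy)-1-(trimethylsilyl)pentadec-1-yn-3-one | C[Si](C)(C)C#CC(=O)CCCCCCCCCCCCOC1CCCCO1 | intermediate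
7 | 13,13-dimethoxy-15-(trimethylsilyl)pentadec-14-yn-1-ol | C[Si](C)(C)C#CC(OC)(OC)CCCCCCCCCCCCO | intermediate
8 | (14Z)-13,13-dimethoxy-15-(trimethylsilyl)pentadec-14-en-1-ol | C[Si](C)(C)/C=C\C(OC)(OC)CCCCCCCCCCCCO | intermediate
9 | [(1Z)-15-bromo-3,3-dimethoxypentadec-1-en-1-yl]trimethylsilane | C[Si](C)(C)/C=C\C(OC)(OC)CCCCCCCCCCCCBr | intermediate
10 | (2E,4E)-hexa-2,4-dien-1-yl acetate (sorbyl acetate) | C/C=C/C=C/COC(C)=O | starting material
11 | [(14Z)-13,13-dimethoxy-15-(trimethylsilyl)pentadec-14-en-1-yl]magnesium bromide | C[Si](C)(C)/C=C\C(OC)(OC)CCCCCCCCCCCC[Mg]Br | intermediate (not isolated)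
12 | [(1Z,17E,19E)-3,3-dimethoxyhenicosa-1,17,19-trien-1-yl]trimethylsilane | C/C=C/C=C/CCCCCCCCCCCCCC(OC)(OC)/C=C\[Si](C)(C)C | intermediate
13 | dimethyl (E)-hex-3-enedioate | COC(=O)C/C=C/CC(=O)OC | starting material
14 | carbonyl oxide of methyl 3-oxopropanoate | COC(=O)CC=[O+][O-] | intermediate (not isolated)
15 | methyl 3-hydroperoxy-3-methoxypropanoate (racemic) | COC(=O)CC(OC)OO | intermediate
16 | methyl 3-methoxy-3-{[(1Z,17E,19E)-3-methoxy-1-(trimethylsilyl)henicosa-1,17,19-trien-3-yl]peroxy}propanoate (mixture of four stereoisomers) | C/C=C/C=C/CCCCCCCCCCCCCC(OC)(/C=C\[Si](C)(C)C)OOC(OC)CC(=O)OC | intermediate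
17 | peroxycarbenium ion from 16 (cation of the ion pair with the catalyst anion) | C/C=C/C=C/CCCCCCCCCCCCCC(OC)(/C=C\[Si](C)(C)C)O[O+]=CCC(=O)OC | intermediate (not isolated)
18 | methyl 2-[(3R,6S)-6-methoxy-6-[(14E,16E)-octadeca-14,16-dien-1-yl]-3,6-dihydro-1,2-dioxin-3-yl]acetate (6-epi-xestin A) | C/C=C/C=C/CCCCCCCCCCCCC[C@@]1(OC)C=C[C@@H](CC(=O)OC)OO1 | intermediate (not isolated)
19 | xestin A, methyl 2-[(3R,6R)-6-methoxy-6-[(14E,16E)-octadeca-14,16-dien-1-yl]-3,6-dihydro-1,2-dioxin-3-yl]acetate | C/C=C/C=C/CCCCCCCCCCCCC[C@]1(OC)C=C[C@@H](CC(=O)OC)OO1 | target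

**Step count and risks**

Total step count: 10. Longest linear sequence: 9 (steps 1–7, 9, 10); step 8 is a one-step branch.

Steps most likely to fail:

1. Step 10 (Proposed new method). What may go wrong:
- irreversible consumption at C6 (acid-induced Hock/Criegee-type O–O heterolysis with migration, or loss of the peroxide fragment) outrunning productive ionization at C3;
- deprotonation of the peroxycarbenium ion next to the ester to an unstable alkenyl peroxide;
- Z→E isomerization of the vinylsilane through the reversibly formed C6 cation;
- insufficient facial discrimination by the chiral anion, or only a weak thermodynamic bias at C6, in which case the 6-epimer would be separated and re-equilibrated with acid.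

Fallback with known chemistry, closing the ring at O2–C3 instead; it sets out from 12 and returns at 19. Iododesilylation of 12 with N-iodosuccinimide (MeCN, 0 °C, dark) with retention should give (1Z,17E,19E)-1-iodo-3,3-dimethoxyhenicosa-1,17,19-triene F1. A ligand-free phase-transfer Heck reaction with methyl acrylate (Pd(OAc)2, K2CO3, Bu4NCl, DMF, rt) should give methyl (2E,4Z,20E,22E)-6,6-dimethoxytetracosa-2,4,20,22-tetraenoate F2. Exchange of one methoxy group with ethereal H2O2 (PPTS) should give methyl (2E,4Z,20E,22E)-6-hydroperoxy-6-methoxytetracosa-2,4,20,22-tetraenoate F3. Amine-catalysed intramolecular oxa-Michael addition of the hydroperoxide (Et2NH, CF3CH2OH), followed by acid-catalysed equilibration of C6 in methanol, should give racemic xestin A F4. Resolution by preparative HPLC on a chiral stationary phase would separate 19 from ent-xestin A F5.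

2. Step 9. What may go wrong: exchange of both methoxy groups at C6, return of the equilibrium by the liberated methanol, geometric isomerization of the vinylsilane through the alkoxyallyl cation, or capture of that cation at C4 instead of C6.

Fallback that replaces the exchange equilibrium by an addition; it sets out from 12 and returns at 16. Elimination of methanol from 12 with TMSOTf/i-Pr2NEt (CH2Cl2, −20 °C) should give [(1Z,17E,19E)-3-methoxyhenicosa-1,3,17,19-tetraen-1-yl]trimethylsilane F6. PPTS-catalysed Markovnikov addition of hydroperoxide 15 across its enol-ether double bond would then give 16 without liberating methanol.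

3. Step 8. What may go wrong: recombination of the hydroperoxide with the co-formed aldehyde during concentration (peroxy-hemiacetal oligomers) and dehydration of the α-methoxy hydroperoxide to the malonate ester during purification.

Fallback that moves the hydroperoxide function to the other fragment; it sets out from 12 and returns at 16, bypassing 15. Exchange of 12 with ethereal H2O2 (PPTS, 0 °C) should give [(1Z,17E,19E)-3-hydroperoxy-3-methoxyhenicosa-1,17,19-trien-1-yl]trimethylsilane F7. Its acid-catalysed addition to commercial methyl (E)-3-methoxyacrylate (CO/C=C/C(=O)OC; peroxyacetalization of an enol ether) would give 16.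

**Further compounds**

F1 | step 10 | (1Z,17E,19E)-1-iodo-3,3-dimethoxyhenicosa-1,17,19-triene | C/C=C/C=C/CCCCCCCCCCCCCC(OC)(OC)/C=C\I
F2 | step 10 | methyl (2E,4Z,20E,22E)-6,6-dimethoxytetracosa-2,4,20,22-tetraenoate | C/C=C/C=C/CCCCCCCCCCCCCC(OC)(OC)/C=C\C=C\C(=O)OC
F3 | step 10 | methyl (2E,4Z,20E,22E)-6-hydroperoxy-6-methoxytetracosa-2,4,20,22-tetraenoate (racemic) | C/C=C/C=C/CCCCCCCCCCCCCC(OC)(OO)/C=C\C=C\C(=O)OC
F4 | step 10 | racemic xestin A | C/C=C/C=C/CCCCCCCCCCCCCC1(OC)C=CC(CC(=O)OC)OO1
F5 | step 10 | ent-xestin A (3S,6S) | C/C=C/C=C/CCCCCCCCCCCCC[C@@]1(OC)C=C[C@H](CC(=O)OC)OO1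
F6 | step 9 | [(1Z,17E,19E)-3-methoxyhenicosa-1,3,17,19-tetraen-1-yl]trimethylsilane (enol-ether geometry not defined) | C/C=C/C=C/CCCCCCCCCCCCC=C(OC)/C=C\[Si](C)(C)C
F7 | step 8 | [(1Z,17E,19E)-3-hydroperoxy-3-methoxyhenicosa-1,17,19-trien-1-yl]trimethylsilane (racemic) | C/C=C/C=C/CCCCCCCCCCCCCC(OC)(OO)/C=C\[Si](C)(C)C
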